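## Analysis of the target

Ring labels used throughout: ring A is the guaiacyl ring on the ketone, ring B the furofuran aryl group that carries the ketone arm, ring C the benzo ring of the dihydrobenzofuran, ring D the guaiacyl ring on dihydrobenzofuran C2.

Compound 35 is built on a cis-fused 3,7-dioxabicyclo[3.3.0]octane (furofuran) whose C7 carries ring B and whose C7′ carries ring C. Ring C is fused to a 2,3-dihydrobenzofuran with ring D on C2 and CH2OH on C3, and ring B carries at C5, ortho to its phenol, a CH(CH2OH)–C(=O)–ring A arm. There are seven stereocentres in three clusters that are insulated from one another by aromatic rings: C7, C8, C8′, C7′ of the furofuran (S, R, R, S; both aryl groups exo), C2 and C3 of the dihydrobenzofuran (S, S; ring D and CH2OH cis, the less stable arrangement), and the (S) α-carbon of the ketone. Within the furofuran, C8 and C8′ fix the ring fusion and C7/C7′ follow from ring closure, whereas the other two clusters each need their own source of asymmetry. The sensitive sites are the α-aryl β-hydroxy ketone (epimerisation, retro-aldol, dehydration, and cyclodehydration with the ortho phenol of ring B to a benzofuran), the three benzylic ether carbons C7, C7′ and dihydrobenzofuran C2 (each para to an oxygen and ionisable in acid), and three free phenols. The exo,exo furofuran is not a deep thermodynamic well, since such systems drift towards the C7 epimer on prolonged acid contact, and the cis-dihydrobenzofuran can go to trans by ring opening; after the rings are made, protic acid and free base therefore have to be kept away. The difficulty is the unsymmetrical furofuran (two different aryl groups, each with a different ortho appendage), the contra-thermodynamic cis ring and a last stereocentre that is configurationally labile. The strategy rests on the C8–C8′ bond and its four flanking carbons: C9′–C8′–C8–C9 maps onto C2–C3–C4–C5 of a butenolide, C7 (ring B) joins C8 as an acyl-anion equivalent at the β-carbon, and C7′ (ring C) joins C8′ as an aldehyde at the α-carbon. One acetal centre at C5 can then relay its configuration to both C8 and C8′, and the two aryl groups arrive as two different reagents.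

## Retrosynthetic reasoning

35 ⇒ 34. Only O–Si bonds are cut. All five hydroxyl groups are carried as silyl ethers so that the last operation is a single buffered fluoride treatment; the end game then needs neither acid (which would ionise C7, C7′ and dihydrobenzofuran C2) nor free base (which would epimerise the ketone α-carbon).

34 ⇒ 25 + 31. The bond between C5 of ring B and the ketone α-carbon is cut. Cutting here, and not at the aryl–carbonyl or the C–CH2O bond, lets the only labile stereocentre be made last, by a stereoconvergent nickel-catalysed arylation of the racemic secondary bromide 31 with the arylzinc 33 (from iodide 25 through 32). The forward reaction has to create a tertiary α-aryl ketone centre without a Brønsted base.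

31 ⇒ 29 ⇒ 28 ⇒ 27 ⇒ 26. The C–Br bond and then the C–CH2O bond are removed; the three-carbon ketone arm of ring A comes from the acetyl group of 26 by hydroxymethylation of its silyl enol ether 27 and α-bromination through enol ether 30.

25 ⇒ 24 ⇒ 22 ⇒ 20. The C–I bond at C5 of ring B is cut. The MOM ether of 20 is the only strong ortho-directing group in the molecule, so lithiation (21) puts the halogen exactly where the arm must go. The MOM group is then exchanged for a silyl ether (23, 24, 25) while no sensitive ketone is present.

20 ⇒ 19 ⇒ 18 ⇒ 17 ⇒ 16. The C2–C3 bond of the dihydrobenzofuran is cut. A carbene at the arylacetate carbon inserting into the benzylic C–H of the ring D benzyl ether forms this bond suprafacially, which is what a cis ring needs, and a chiral dirhodium catalyst can set both centres. The arylacetate 17 comes from the aryl bromide 16, so the bromine of ring C is the handle for the annulation.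

16 ⇒ 13 + 15, 15 ⇒ 14 ⇒ 1. The benzylic C–O bond of the aryl benzyl ether is cut; ring D is introduced as its benzyl alcohol 15 under neutral redox-condensation conditions, which avoids a labile electron-rich benzyl halide.

13 ⇒ 12. The two C–O bonds O–C7 and O–C7′ of the furofuran are cut. Forward, both benzylic carbinols ionise and each cation is captured by the primary hydroxyl on the other half, so the carbinol configurations of 12 do not matter. Ring C must enter this step as the free phenol, because an oxygen flanked by bromine and methoxy is twisted out of conjugation once it carries a bulky group and would no longer stabilise the C7′ cation.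

12 ⇒ 11 ⇒ 10. Functional-group changes only: the lactone, the acetal carbon and the ketone are taken back from the alcohol level, the menthyl auxiliary and the pivalate are restored, and the ketone is re-masked as the dithiane.

10 ⇒ 4 + 7 + 6. The bonds C7–C8 and C8′–C7′ are cut in one operation: lithiated 4 (8) adds to the β-carbon of 7 and the enolate 9 is trapped by 6. Nothing else gives the unsymmetrical C7–C8–C8′–C7′ chain with both ring-fusion centres set from one purchased stereocentre.

4 ⇒ 3 ⇒ 1 + 2; 6 ⇒ 5. Protecting-group and dithioacetal chemistry on commercial aldehydes.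

## Alternatives that were turned down

Alternative 1: Here ring C itself is made. The disconnection cuts the C3a–C7a and C4–C5 bonds of the benzofuran in A1 (the dimethyl acetal of the ring C/ring D aldehyde). Forward, heating the 3-alkoxy-2-pyrone A2, whose oxygen tether ends in a terminal alkyne, gives an intramolecular Diels–Alder adduct that loses its lactone bridge by decarboxylation and aromatises to A1. For it: the substitution pattern of ring C is fixed by construction, the cis C2/C3 pair is set in an open-chain precursor before any ring exists, and no carbene or late-stage metalation is needed. Against it: the step delivers only one quarter of the molecule, and it builds a benzene ring that compound 5 supplies from the bottle. A2 needs a trisubstituted pyrone plus an enantiopure benzylic–propargylic stereodiad, which costs many steps. The unactivated alkyne needs high temperature while the tether holds a benzylic aryl ether para to a silyloxy group that can ionise or eliminate. The furofuran, ring B and the ketone arm are all still to be made afterwards. On one point it is stronger: the cis relationship does not depend on an enantioselective catalyst acting on a large substrate. The chosen route offers in its place a catalyst-controlled insertion (step 13) on a core that is already assembled, at a far lower step count.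

Alternative 2: The target hides a C2 axis: each furofuran aryl group carries, ortho to oxygen, a 2-aryl-3-oxypropanoyl unit, once as the open ketone and once cyclised to the dihydrobenzofuran. The disconnection cuts both aryl–carbonyl bonds of the C2-symmetric bis-ketone A3. Forward, the bis(thioester) A4 couples twice with the boronic acid A5 under Pd2(dba)3, tri(2-furyl)phosphine and copper thiophene-2-carboxylate (a base-free acyl coupling of the Liebeskind–Srogl type). For it: two-directional synthesis halves the number of operations up to A3, a symmetric furofuran is simpler to make than an unsymmetrical one, and the base-free coupling respects the α-stereocentres. In step economy up to A3 it is stronger than the chosen route. Against it: after A3 the symmetry has to be broken. Exactly one of two identical ketones must be reduced and one of two identical MOM ethers removed, which is a statistical operation. The dihydrobenzofuran would then close by substitution at a benzylic carbinol para to oxygen, which goes through a cation and favours the trans ring, whereas 35 is cis. Two labile α-aryl carbonyl centres have to be made enantioselectively in A4 and carried through. The chosen route differentiates the two halves in the first C–C bond-forming step and sets the cis ring by a suprafacial insertion, so it has no statistical step.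

Alternative 3: The disconnection cuts the O–C7′ bond of a furofuranone. Forward, Sc(OTf)3 ionises the C8–C7′ bond of the donor–acceptor cyclopropane A7 (a 3-oxabicyclo[3.1.0]hexane tert-butyl ester), the ester carbonyl oxygen captures the benzylic cation and dealkylation gives the cis-fused lactone A6. For it: the C7′ cation is stabilised by the ring-fused, coplanar oxygen of the finished dihydrobenzofuran, so this closure is better supported electronically than closure on a bromo-substituted ring; on that point it is stronger, and the chosen route answers by freeing the ring C phenol before closure (step 6). The rings are also made one at a time, which suits two different aryl groups. Against it: A7 needs an enantioselective cyclopropanation with a quaternary ester carbon. The Lewis acid that opens the cyclopropane can equally ionise the C2–O bond of the cis-dihydrobenzofuran, which has an aryl oxide leaving group, and turn it trans. C9 arrives as a carbonyl and must be taken down to CH2 in further steps next to an aryl bromide. The ketone arm on ring B is still missing. The chosen route makes both tetrahydrofuran rings in one operation before the acid-sensitive cis ring exists and needs no deoxygenation.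

Key step: step 4

Remarks on the chemistry:
a) Compounds 10 and 11 are expected as mixtures of epimers at the carbinol carbon (one epimer drawn), and 12 as a mixture at both benzylic carbinols; step 7 erases these centres.
b) The antipodes of the two chiral catalysts (written as Rh2(R-PTTL)4 in step 13 and as one antipode of the pybox ligand in step 22) are those expected to give the drawn configurations; the sense of induction would be confirmed on a model substrate first and the mirror-image catalyst used if required.

## Route

Step 1
Reactants: 1 vanillin; 2 propane-1,3-dithiol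
Product: 3 4-(1,3-dithian-2-yl)-2-methoxyphenol
Conditions: BF3·OEt2 (0.1 equiv), CH2Cl2, 0 °C to rt
Reagents that add atoms: none
Why: Lewis-acid-catalysed dithioacetalisation of an aromatic aldehyde tolerates the free phenol; the MOM group is put on afterwards because it would not survive BF3·OEt2 together with a thiol.

Step 2
Reactants: 3 4-(1,3-dithian-2-yl)-2-methoxyphenol
Product: 4 2-[3-methoxy-4-(methoxymethoxy)phenyl]-1,3-dithiane
Conditions: MOMCl, i-Pr2NEt, CH2Cl2, 0 °C to rt
Reagents that add atoms: chloromethyl methyl ether, COCCl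
Why: O-alkylation of the phenol; the MOM ether is stable to n-BuLi, keeps the para oxygen of ring B a good donor for step 7 and later directs the ortho-lithiation of step 15.

Step 3
Reactants: 5 5-bromovanillin
Product: 6 2-bromo-4-formyl-6-methoxyphenyl pivalate
Conditions: PivCl, Et3N, DMAP (cat.), CH2Cl2, 0 °C
Reagents that add atoms: pivaloyl chloride, CC(C)(C)C(=O)Cl
Why: Acylation of the acidic phenol; the hindered, non-enolisable ester is inert to a lithium enolate at −78 °C and is removed by the hydride of step 6, so that ring C reaches the ring closure as a free phenol.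

Step 4
Reactants: 4 2-[3-methoxy-4-(methoxymethoxy)phenyl]-1,3-dithiane; 7 (5R)-5-[(1R,2S,5R)-menthyloxy]furan-2(5H)-one; 6 2-bromo-4-formyl-6-methoxyphenyl pivalate
Product: 10 (3S,4R,5R)-3-[(S)-(3-bromo-5-methoxy-4-pivaloyloxyphenyl)(hydroxy)methyl]-4-{2-[3-methoxy-4-(methoxymethoxy)phenyl]-1,3-dithian-2-yl}-5-[(1R,2S,5R)-menthyloxy]dihydrofuran-2(3H)-one, via 2-lithio-1,3-dithiane 8 (not isolated), via lithium lactone enolate 9 (not isolated)
Conditions: n-BuLi (1.05 equiv), THF, −78 °C; 7, −78 °C; 6 (1.2 equiv), −78 °C; AcOH, −78 °C
Reagents that add atoms: none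
Why: n-BuLi removes the C2–H of 4 to give the aryl- and sulfur-stabilised anion 8, a soft acyl-anion equivalent that adds 1,4 to butenolide 7 at C4 from the face opposite the C5 menthyloxy group, so the (5R) acetal centre sets C4 (the later C8) as R. The lithium enolate 9 is planar at C3 and shielded on one face by the bulky dithianyl group, so aldehyde 6 is taken up anti to it and C3 (the later C8′) becomes S in a trans,trans lactone; the carbinol centre forms without useful control and is left so because step 7 erases it. The closest known reaction type is the tandem conjugate addition–aldol coupling of lithiated 2-aryl-1,3-dithianes with 5-alkoxybutenolides and aromatic aldehydes. No ring is closed; the two bonds C7–C8 and C8′–C7′ and two controlled stereocentres are made. The step needs 1,4- over 1,2-addition, which the delocalised anion secures, enolate trapping faster than proton transfer, which −78 °C and an aldehyde without α-hydrogen secure, and attack on the aldehyde rather than the ester, which the hindered pivalate secures. The cold acetic acid quench prevents retro-aldol and acyl migration on warming.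

Step 5
Reactants: 10 the dithiane adduct
Product: 11 (3S,4R,5R)-3-[(3-bromo-5-methoxy-4-pivaloyloxyphenyl)(hydroxy)methyl]-4-[3-methoxy-4-(methoxymethoxy)benzoyl]-5-[(1R,2S,5R)-menthyloxy]dihydrofuran-2(3H)-one
Conditions: Hg(ClO4)2·3H2O (2.2 equiv), CaCO3, THF–H2O (5:1), 0 °C
Reagents that add atoms: water, O
Why: Thiophilic metal-assisted hydrolysis of the dithioacetal under carbonate buffering leaves the MOM ether, the pivalate, the aryl bromide and the menthyl acetal untouched; the trans,trans lactone is the stable arrangement, so the centre next to the new ketone does not drift.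

Step 6
Reactants: 11 the keto lactone
Product: 12 (2R,3R)-1-(3-bromo-4-hydroxy-5-methoxyphenyl)-2,3-bis(hydroxymethyl)-4-[3-methoxy-4-(methoxymethoxy)phenyl]butane-1,4-diol (mixture at C1 and C4)
Conditions: LiAlH4 (5 equiv), THF, 0 °C to rt; aq. Rochelle salt
Reagents that add atoms: none
Why: Hydride reduces the ketone, the lactone carbonyl and, after collapse of the hemiacetal, the acetal carbon (releasing menthol), and cleaves the pivalate; C8 and C8′ are not touched and the aryl bromide is inert at this temperature.

Step 7
Reactants: 12 the pentaol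
Product: 13 2-bromo-6-methoxy-4-{(1S,3aR,4S,6aR)-4-[3-methoxy-4-(methoxymethoxy)phenyl]tetrahydro-1H,3H-furo[3,4-c]furan-1-yl}phenol
Conditions: CSA (0.2 equiv), 4 Å MS, CH2Cl2–THF (4:1), 0 °C to rt; Et3N quench at full conversion
Reagents that add atoms: none
Why: Acid-catalysed double cyclodehydration: each benzylic carbinol ionises to a cation stabilised by its para oxygen (the free phenol on ring C, the MOM ether on ring B) and is captured 5-exo by the primary hydroxyl of the other half, which erases both carbinol configurations. Each ring closes with the aryl group trans to the substituent on the neighbouring carbon, giving the exo,exo isomer (C7 and C7′ both S); the reaction is stopped at conversion because longer acid contact would start equilibration towards the C7 epimer, and the catalytic sulfonic acid in an aprotic medium spares the aryl MOM ether.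

Step 8
Reactants: 1 vanillin
Product: 14 3-methoxy-4-(triisopropylsilyloxy)benzaldehyde
Conditions: TIPSCl, imidazole, DMF, rt
Reagents that add atoms: triisopropylsilyl chloride, CC(C)[Si](Cl)(C(C)C)C(C)C
Why: Silylation of the phenol; the bulky silyl ether survives the organometallic, hydride and Lewis-acid steps that follow and is not an ortho-directing group.

Step 9
Reactants: 14 3-methoxy-4-(triisopropylsilyloxy)benzaldehyde
Product: 15 [3-methoxy-4-(triisopropylsilyloxy)phenyl]methanol
Conditions: NaBH4, MeOH, 0 °C
Reagents that add atoms: none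
Why: Borohydride reduction of an aromatic aldehyde to the benzyl alcohol.

Step 10
Reactants: 13 the furofuran bromophenol; 15 [3-methoxy-4-(triisopropylsilyloxy)phenyl]methanol
Product: 16 the 3-methoxy-4-(triisopropylsilyloxy)benzyl ether of 13 at the ring C phenol
Conditions: PPh3, DIAD, THF, 0 °C to rt
Reagents that add atoms: none
Why: Mitsunobu etherification: the acidic bromophenol is the pronucleophile and the primary benzylic alcohol is activated, so neither base nor a labile electron-rich benzyl halide is needed; no stereocentre is involved.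

Step 11
Reactants: 16 the aryl bromide
Product: 17 the methyl arylacetate in which CH2CO2Me replaces the bromine of 16
Conditions: BrZnCH2CO2Me (2 equiv, from methyl bromoacetate and Zn), Pd(dba)2 (3 mol %), P(t-Bu)3 (3 mol %), THF, rt to 50 °C
Reagents that add atoms: bromo(2-methoxy-2-oxoethyl)zinc, Br[Zn]CC(=O)OC
Why: Negishi-type α-arylation of an ester zinc enolate (Reformatsky reagent) with an aryl bromide under zerovalent palladium; the neutral conditions tolerate the MOM and silyl ethers and the benzylic ethers.

Step 12
Reactants: 17 the methyl arylacetate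
Product: 18 the methyl aryldiazoacetate (C=N2 in place of the CH2 of 17)
Conditions: p-ABSA, DBU, MeCN, 0 °C to rt
Reagents that add atoms: 4-acetamidobenzenesulfonyl azide, CC(=O)Nc1ccc(cc1)S(=O)(=O)N=[N+]=[N-]
Why: Regitz diazo transfer to the benzylic ester position, the standard entry to donor/acceptor diazo compounds from 2-alkoxyphenylacetates.

Step 13
Reactants: 18 the methyl aryldiazoacetate
Product: 19 methyl (2S,3R)-cis-7-methoxy-2-[3-methoxy-4-(triisopropylsilyloxy)phenyl]-2,3-dihydrobenzofuran-3-carboxylate carrying the furofuran of 13 at C5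
Conditions: Rh2(R-PTTL)4 (2 mol %), toluene, −78 to −40 °C
Reagents that add atoms: none
Why: Intramolecular 1,5 C–H insertion of a donor/acceptor rhodium carbene into the benzylic C–H of the ring D benzyl ether, a known route to cis-2-aryl-2,3-dihydrobenzofuran-3-carboxylates. The concerted, suprafacial insertion gives the cis ring kinetically and the chiral carboxylate ligands of dirhodium tetrakis[N-phthaloyl-(R)-tert-leucinate] select the diastereotopic hydrogen and carbene face, setting C2 and C3 together; no base is present, so the cis ester does not epimerise.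

Step 14
Reactants: 19 the cis ester
Product: 20 the cis alcohol (2S,3S) in which CH2OH replaces the CO2Me of 19
Conditions: DIBAL-H (3 equiv), CH2Cl2, −78 °C; aq. Rochelle salt
Reagents that add atoms: none
Why: Low-temperature reduction with a Lewis-acidic, non-basic hydride takes the ester to the primary alcohol faster than C3 can epimerise; once reduced, C3 is no longer acidic and the cis relationship is locked.

Step 15
Reactants: 20 the cis alcohol
Product: 22 the aryl iodide (iodine at C5 of ring B of 20), via dilithio species 21 (not isolated)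
Conditions: n-BuLi (2.4 equiv), THF, −78 to −10 °C; I2, THF, −78 °C; aq. Na2S2O3
Reagents that add atoms: iodine, II
Why: Directed ortho-metalation: after the alkoxide has formed, the MOM ether directs lithiation to C5 of ring B, the only position ortho to it, while the methoxy groups and the bulky silyl ether are much weaker directors; iodinolysis of the aryllithium fixes the position.

Step 16
Reactants: 22 the aryl iodide
Product: 24 the iodophenol alcohol (MOM of 22 replaced by H), via bis(trimethylsilyl) ether 23 (not isolated)
Conditions: TMSOTf (4 equiv), 2,2′-bipyridyl (6 equiv), CH2Cl2, 0 °C to rt; then H2O, rt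
Reagents that add atoms: none
Why: The silyl triflate–bipyridyl pair converts an aryl MOM ether into the aryl silyl ether without free protic acid, so the benzylic ethers of the furofuran and of the cis-dihydrobenzofuran are not ionised; water then cleaves both trimethylsilyl ethers.

Step 17
Reactants: 24 the iodophenol alcohol
Product: 25 the bis(tert-butyldimethylsilyl) ether of 24
Conditions: TBSCl (3 equiv), imidazole, DMF, rt to 40 °C
Reagents that add atoms: tert-butyldimethylsilyl chloride, CC(C)(C)[Si](C)(C)Cl
Why: Silylation of the phenol and the primary alcohol in one operation; from here every protected oxygen is a silyl ether and one fluoride step can finish the synthesis.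

Step 18
Reactants: 26 acetovanillone
Product: 27 trimethyl{2-methoxy-4-[1-(trimethylsilyloxy)ethenyl]phenoxy}silane
Conditions: TMSOTf (2.3 equiv), Et3N (3 equiv), CH2Cl2, 0 °C
Reagents that add atoms: trimethylsilyl triflate, C[Si](C)(C)OS(=O)(=O)C(F)(F)F
Why: Soft enolisation gives the silyl enol ether of the methyl ketone and silylates the phenol at the same time.

Step 19
Reactants: 27 the silyl enol ether
Product: 28 3-hydroxy-1-(4-hydroxy-3-methoxyphenyl)propan-1-one
Conditions: aq. HCHO (37 %), Yb(OTf)3 (10 mol %), THF–H2O, rt
Reagents that add atoms: formaldehyde, C=O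
Why: Mukaiyama aldol with aqueous formaldehyde under a water-tolerant lanthanide triflate; the product is a ketone and no longer an enol ether, so only one hydroxymethyl group is introduced, and the aryl silyl ether hydrolyses in the aqueous medium.

Step 20
Reactants: 28 3-hydroxy-1-(4-hydroxy-3-methoxyphenyl)propan-1-one
Product: 29 3-(tert-butyldimethylsilyloxy)-1-[4-(tert-butyldimethylsilyloxy)-3-methoxyphenyl]propan-1-one
Conditions: TBSCl (2.5 equiv), imidazole, DMF, rt
Reagents that add atoms: tert-butyldimethylsilyl chloride, CC(C)(C)[Si](C)(C)Cl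
Why: Silylation of the phenol and the primary alcohol.

Step 21
Reactants: 29 the bis-silylated ketone
Product: 31 rac-2-bromo-3-(tert-butyldimethylsilyloxy)-1-[4-(tert-butyldimethylsilyloxy)-3-methoxyphenyl]propan-1-one, via trimethylsilyl enol ether 30 (not isolated)
Conditions: TMSOTf, Et3N, CH2Cl2, 0 °C; solvent exchange; NBS, THF, −78 to 0 °C
Reagents that add atoms: N-bromosuccinimide, BrN1C(=O)CCC1=O
Why: α-Bromination through the silyl enol ether avoids both hydrogen bromide, which would cleave the silyl ethers, and a lithium enolate, which could expel the β-silyloxy group; the bromide is racemic by design because step 22 is stereoconvergent.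

Step 22
Reactants: 25 the aryl iodide; 31 the racemic α-bromoketone
Product: 34 the pentasilyl ether of 35 with the (S) α-carbon, via arylmagnesium chloride 32 (not isolated), via arylzinc iodide 33 (not isolated)
Conditions: i-PrMgCl·LiCl, THF, −15 to 0 °C; ZnI2, 0 °C; solvent exchange to glyme; 31 (1.5 equiv), NiCl2·glyme (10 mol %), chiral pybox ligand [2,6-bis(4-phenyl-4,5-dihydrooxazol-2-yl)pyridine, one antipode] (13 mol %), glyme–THF, −30 °C
Reagents that add atoms: none
Why: Iodine–magnesium exchange and transmetalation give the arylzinc iodide without an aryllithium, which would suffer silyl migration from the ortho oxygen. The nickel-catalysed stereoconvergent Negishi arylation of racemic α-bromoketones funnels both enantiomers of 31 through an α-keto radical that is captured by the chiral aryl–nickel complex, so the ligand alone sets the (S) centre. No Brønsted base is present, so the tertiary α-aryl ketone does not racemise.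

Step 23
Reactants: 34 the pentasilyl ether
Product: 35 the target
Conditions: TBAF (8 equiv), AcOH (8 equiv), THF, 0 °C to rt
Reagents that add atoms: none
Why: Fluoride buffered with acetic acid cleaves the three aryl and two primary alkyl silyl ethers in a nearly neutral medium, which protects the epimerisable α-carbon, the β-hydroxy ketone and the three acid-labile benzylic ethers.

## Compound list

1 | vanillin | COc1cc(C=O)ccc1O | starting material
2 | propane-1,3-dithiol | SCCCS | starting material
3 | 4-(1,3-dithian-2-yl)-2-methoxyphenol | COc1cc(ccc1O)C1SCCCS1 | intermediate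
4 | 2-[3-methoxy-4-(methoxymethoxy)phenyl]-1,3-dithiane | COCOc1ccc(cc1OC)C1SCCCS1 | intermediate
5 | 5-bromovanillin | COc1cc(C=O)cc(Br)c1O | starting material
6 | 2-bromo-4-formyl-6-methoxyphenyl pivalate | COc1cc(C=O)cc(Br)c1OC(=O)C(C)(C)C | intermediate
7 | (5R)-5-[(1R,2S,5R)-menthyloxy]furan-2(5H)-one | O=C1O[C@@H](O[C@@H]2C[C@H](C)CC[C@H]2C(C)C)C=C1 | starting material
8 | 2-lithio-2-[3-methoxy-4-(methoxymethoxy)phenyl]-1,3-dithiane | [Li]C1(SCCCS1)c1ccc(OCOC)c(OC)c1 | intermediate (not isolated)
9 | lithium enolate of the (4R,5R)-4-dithianyl-5-menthyloxy lactone | [Li]OC1=C[C@@H](C2(SCCCS2)c2ccc(OCOC)c(OC)c2)[C@H](O[C@@H]2C[C@H](C)CC[C@H]2C(C)C)O1 | intermediate (not isolated)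
10 | (3S,4R,5R)-3-[(S)-(3-bromo-5-methoxy-4-pivaloyloxyphenyl)(hydroxy)methyl]-4-{2-[3-methoxy-4-(methoxymethoxy)phenyl]-1,3-dithian-2-yl}-5-menthyloxydihydrofuran-2(3H)-one (carbinol epimer drawn) | O=C1O[C@@H](O[C@@H]2C[C@H](C)CC[C@H]2C(C)C)[C@H](C2(SCCCS2)c2ccc(OCOC)c(OC)c2)[C@H]1[C@H](O)c1cc(OC)c(OC(=O)C(C)(C)C)c(Br)c1 | intermediate
11 | keto lactone: C=O in place of the dithiane of 10 | O=C1O[C@@H](O[C@@H]2C[C@H](C)CC[C@H]2C(C)C)[C@H](C(=O)c2ccc(OCOC)c(OC)c2)[C@H]1[C@H](O)c1cc(OC)c(OC(=O)C(C)(C)C)c(Br)c1 | intermediate
12 | (2R,3R)-1-(3-bromo-4-hydroxy-5-methoxyphenyl)-2,3-bis(hydroxymethyl)-4-[3-methoxy-4-(methoxymethoxy)phenyl]butane-1,4-diol (C1, C4 mixtures) | OC[C@H](C(O)c1ccc(OCOC)c(OC)c1)[C@H](CO)C(O)c1cc(OC)c(O)c(Br)c1 | intermediate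
13 | 2-bromo-6-methoxy-4-{(1S,3aR,4S,6aR)-4-[3-methoxy-4-(methoxymethoxy)phenyl]tetrahydro-1H,3H-furo[3,4-c]furan-1-yl}phenol | COCOc1ccc(cc1OC)[C@H]1OC[C@H]2[C@@H]1CO[C@@H]2c1cc(OC)c(O)c(Br)c1 | intermediate
14 | 3-methoxy-4-(triisopropylsilyloxy)benzaldehyde | COc1cc(C=O)ccc1O[Si](C(C)C)(C(C)C)C(C)C | intermediate
15 | [3-methoxy-4-(triisopropylsilyloxy)phenyl]methanol | COc1cc(CO)ccc1O[Si](C(C)C)(C(C)C)C(C)C | intermediate
16 | 3-methoxy-4-(triisopropylsilyloxy)benzyl ether of 13 | COCOc1ccc(cc1OC)[C@H]1OC[C@H]2[C@@H]1CO[C@@H]2c1cc(OC)c(OCc2ccc(O[Si](C(C)C)(C(C)C)C(C)C)c(OC)c2)c(Br)c1 | intermediate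
17 | methyl arylacetate (CH2CO2Me in place of Br of 16) | COCOc1ccc(cc1OC)[C@H]1OC[C@H]2[C@@H]1CO[C@@H]2c1cc(OC)c(OCc2ccc(O[Si](C(C)C)(C(C)C)C(C)C)c(OC)c2)c(CC(=O)OC)c1 | intermediate
18 | methyl aryldiazoacetate derived from 17 | COCOc1ccc(cc1OC)[C@H]1OC[C@H]2[C@@H]1CO[C@@H]2c1cc(OC)c(OCc2ccc(O[Si](C(C)C)(C(C)C)C(C)C)c(OC)c2)c(c1)C(=[N+]=[N-])C(=O)OC | intermediate
19 | methyl (2S,3R)-cis-2,3-dihydrobenzofuran-3-carboxylate on the furofuran of 13 | COCOc1ccc(cc1OC)[C@H]1OC[C@H]2[C@@H]1CO[C@@H]2c1cc(OC)c2c(c1)[C@@H](C(=O)OC)[C@@H](c1ccc(O[Si](C(C)C)(C(C)C)C(C)C)c(OC)c1)O2 | intermediate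
20 | (2S,3S)-cis-3-(hydroxymethyl)dihydrobenzofuran (CH2OH in place of CO2Me of 19) | COCOc1ccc(cc1OC)[C@H]1OC[C@H]2[C@@H]1CO[C@@H]2c1cc(OC)c2c(c1)[C@@H](CO)[C@@H](c1ccc(O[Si](C(C)C)(C(C)C)C(C)C)c(OC)c1)O2 | intermediate
21 | dilithio species: lithium alkoxide of 20 lithiated at C5 of ring B | COCOc1c([Li])cc(cc1OC)[C@H]1OC[C@H]2[C@@H]1CO[C@@H]2c1cc(OC)c2c(c1)[C@@H](CO[Li])[C@@H](c1ccc(O[Si](C(C)C)(C(C)C)C(C)C)c(OC)c1)O2 | intermediate (not isolated)
22 | aryl iodide: 20 with iodine at C5 of ring B | COCOc1c(I)cc(cc1OC)[C@H]1OC[C@H]2[C@@H]1CO[C@@H]2c1cc(OC)c2c(c1)[C@@H](CO)[C@@H](c1ccc(O[Si](C(C)C)(C(C)C)C(C)C)c(OC)c1)O2 | intermediate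
23 | bis(trimethylsilyl) ether: OTMS in place of OMOM and of OH of 22 | C[Si](C)(C)Oc1c(I)cc(cc1OC)[C@H]1OC[C@H]2[C@@H]1CO[C@@H]2c1cc(OC)c2c(c1)[C@@H](CO[Si](C)(C)C)[C@@H](c1ccc(O[Si](C(C)C)(C(C)C)C(C)C)c(OC)c1)O2 | intermediate (not isolated)
24 | iodophenol alcohol (22 without MOM) | Oc1c(I)cc(cc1OC)[C@H]1OC[C@H]2[C@@H]1CO[C@@H]2c1cc(OC)c2c(c1)[C@@H](CO)[C@@H](c1ccc(O[Si](C(C)C)(C(C)C)C(C)C)c(OC)c1)O2 | intermediate
25 | bis(tert-butyldimethylsilyl) ether of 24 | CC(C)(C)[Si](C)(C)Oc1c(I)cc(cc1OC)[C@H]1OC[C@H]2[C@@H]1CO[C@@H]2c1cc(OC)c2c(c1)[C@@H](CO[Si](C)(C)C(C)(C)C)[C@@H](c1ccc(O[Si](C(C)C)(C(C)C)C(C)C)c(OC)c1)O2 | intermediate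
26 | acetovanillone | CC(=O)c1ccc(O)c(OC)c1 | starting material
27 | trimethyl{2-methoxy-4-[1-(trimethylsilyloxy)ethenyl]phenoxy}silane | C=C(O[Si](C)(C)C)c1ccc(O[Si](C)(C)C)c(OC)c1 | intermediate
28 | 3-hydroxy-1-(4-hydroxy-3-methoxyphenyl)propan-1-one | OCCC(=O)c1ccc(O)c(OC)c1 | intermediate
29 | 3-(tert-butyldimethylsilyloxy)-1-[4-(tert-butyldimethylsilyloxy)-3-methoxyphenyl]propan-1-one | CC(C)(C)[Si](C)(C)OCCC(=O)c1ccc(O[Si](C)(C)C(C)(C)C)c(OC)c1 | intermediate
30 | (Z)-trimethylsilyl enol ether of 29 | C[Si](C)(C)O/C(=C\CO[Si](C)(C)C(C)(C)C)c1ccc(O[Si](C)(C)C(C)(C)C)c(OC)c1 | intermediate (not isolated)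
31 | rac-2-bromo-3-(tert-butyldimethylsilyloxy)-1-[4-(tert-butyldimethylsilyloxy)-3-methoxyphenyl]propan-1-one | CC(C)(C)[Si](C)(C)OCC(Br)C(=O)c1ccc(O[Si](C)(C)C(C)(C)C)c(OC)c1 | intermediate
32 | arylmagnesium chloride: MgCl in place of I of 25 | CC(C)(C)[Si](C)(C)Oc1c([Mg]Cl)cc(cc1OC)[C@H]1OC[C@H]2[C@@H]1CO[C@@H]2c1cc(OC)c2c(c1)[C@@H](CO[Si](C)(C)C(C)(C)C)[C@@H](c1ccc(O[Si](C(C)C)(C(C)C)C(C)C)c(OC)c1)O2 | intermediate (not isolated)
33 | arylzinc iodide: ZnI in place of I of 25 | CC(C)(C)[Si](C)(C)Oc1c([Zn]I)cc(cc1OC)[C@H]1OC[C@H]2[C@@H]1CO[C@@H]2c1cc(OC)c2c(c1)[C@@H](CO[Si](C)(C)C(C)(C)C)[C@@H](c1ccc(O[Si](C(C)C)(C(C)C)C(C)C)c(OC)c1)O2 | intermediate (not isolated)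
34 | pentasilyl ether of 35: TBS on the ring A and ring B phenols and on both primary alcohols, TIPS on the ring D phenol; α-carbon (S) | COc1cc(C(=O)[C@H](CO[Si](C)(C)C(C)(C)C)c2cc([C@H]3OC[C@H]4[C@@H]3CO[C@@H]4c3cc(OC)c4c(c3)[C@@H](CO[Si](C)(C)C(C)(C)C)[C@@H](c3ccc(O[Si](C(C)C)(C(C)C)C(C)C)c(OC)c3)O4)cc(OC)c2O[Si](C)(C)C(C)(C)C)ccc1O[Si](C)(C)C(C)(C)C | intermediate
35 | CNP0174045.1 | COc1cc(C(=O)[C@H](CO)c2cc([C@H]3OC[C@H]4[C@@H]3CO[C@@H]4c3cc(OC)c4c(c3)[C@@H](CO)[C@@H](c3ccc(O)c(OC)c3)O4)cc(OC)c2O)ccc1O | target

## Step count and least certain steps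

Total: 23 steps. Longest linear sequence: 16 steps from vanillin (steps 1, 2, 4–7, 10–17, 22, 23).

Step 4 (key step). Most likely to go wrong: incomplete trapping of the enolate, because 9 is protonated before it meets the aldehyde, the aldolate reverts by retro-aldol, or the aldolate picks up the pivaloyl group from a second molecule of 6. Fallback, from 4 and 7, returning at 10: the conjugate addition is run alone and 9 is protonated at −78 °C to give (4R,5R)-4-{2-[3-methoxy-4-(methoxymethoxy)phenyl]-1,3-dithian-2-yl}-5-menthyloxydihydrofuran-2(3H)-one F1, which is purified. F1 is then enolised with LDA, transmetalated with ZnCl2 to the less basic zinc enolate, and added to 6 in a separate aldol step to give 10.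

Step 7. Most likely to go wrong: loss of the MOM ether under the acid, closure of one ring with the aryl group endo or later acid-induced drift to the C7 epimer, and competing capture of a cation by the other benzylic hydroxyl. Fallback, from 12, returning at 16: the MOM group is given up on purpose. Aqueous HCl in THF closes both rings with both para-phenols free and gives the bisphenol 2-bromo-4-[(1S,3aR,4S,6aR)-4-(4-hydroxy-3-methoxyphenyl)tetrahydro-1H,3H-furo[3,4-c]furan-1-yl]-6-methoxyphenol F2. Mitsunobu etherification with one equivalent of 15 takes the more acidic bromophenol and gives the mono-benzyl ether F3, and MOMCl with i-Pr2NEt on the remaining ring B phenol gives 16.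

Step 13. Most likely to go wrong: insufficient catalyst control over the carbene face on this large substrate, or diversion of the carbene into dimerisation or addition to an electron-rich ring. Fallback, from 13 (with 14 as the source of the side chain), returning at 20: C2 is set by asymmetric O-alkylation, the ring is closed at the bromide, and C3 is set by hydroboration. Aldehyde 14 with ethynylmagnesium bromide and then methyl chloroformate gives rac-1-[3-methoxy-4-(triisopropylsilyloxy)phenyl]prop-2-yn-1-yl methyl carbonate F4. Copper-catalysed enantioselective propargylic etherification of 13 with F4 (CuOTf·½C6H6, chiral pybox ligand, i-Pr2NEt) gives the (S)-propargylic aryl ether F5. Reductive 5-exo-dig cyclisation at the bromide (Pd(OAc)2, PPh3, HCO2Na, DMF) gives the 3-methylene-2,3-dihydrobenzofuran F6. Hydroboration with 9-BBN from the face opposite ring D and oxidation with NaBO3 places CH2OH cis to ring D and gives 20.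

Step 15. Most likely to go wrong: competing deprotonation at a benzylic ether carbon (with ring opening) or at a position ortho to a methoxy group. Fallback, from 20, returning at 24: the MOM group is removed first (TMSOTf, 2,2′-bipyridyl; water) to give the free phenol F7, and the phenol itself then directs electrophilic ortho-iodination (benzyltrimethylammonium dichloroiodate, NaHCO3, CH2Cl2–MeOH) at C5 of ring B, the para position being blocked, to give 24.

Step 22. Most likely to go wrong: slow transmetalation or eroded stereoinduction because the arylzinc carries an ortho silyloxy group, and β-elimination of the silyloxy group from the nickel-bound ketone fragment. Fallback, from 25, returning at 35: the C–C bond and the stereocentre are made separately. Compound 26 is silylated to 1-[4-(tert-butyldimethylsilyloxy)-3-methoxyphenyl]ethanone F8. Palladium-catalysed α-arylation of F8 with 25 (Pd2(dba)3, XPhos, K3PO4, toluene) gives the deoxybenzoin F9. TMSOTf and Et3N give its (Z)-trimethylsilyl enol ether F10. Catalytic asymmetric hydroxymethylation with aqueous formaldehyde (Sc(OTf)3, chiral 2,2′-bipyridine diol ligand) gives the (S)-β-hydroxy ketone F11, whose primary alcohol is already free. The buffered fluoride of step 23 then gives 35.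

Step 23. Most likely to go wrong: epimerisation of the α-carbon, β-elimination or retro-aldol under fluoride, and acid-promoted cyclodehydration of the ortho-phenol onto the ketone. Fallback, from 34, returning at 35: stereoretention is no longer required. The deprotection is run to completion and the product is taken as a mixture of 35 and its α-epimer (R)-epi-35 F12. These are diastereomers, because the rest of the molecule is enantiopure, and are separated by preparative HPLC; F12 is re-equilibrated with a trace of amine base and recycled.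

## Further compounds

F1 | step 4 | (4R,5R)-4-{2-[3-methoxy-4-(methoxymethoxy)phenyl]-1,3-dithian-2-yl}-5-[(1R,2S,5R)-menthyloxy]dihydrofuran-2(3H)-one | O=C1O[C@@H](O[C@@H]2C[C@H](C)CC[C@H]2C(C)C)[C@H](C2(SCCCS2)c2ccc(OCOC)c(OC)c2)C1
F2 | step 7 | 2-bromo-4-[(1S,3aR,4S,6aR)-4-(4-hydroxy-3-methoxyphenyl)tetrahydro-1H,3H-furo[3,4-c]furan-1-yl]-6-methoxyphenol | COc1cc(ccc1O)[C@H]1OC[C@H]2[C@@H]1CO[C@@H]2c1cc(OC)c(O)c(Br)c1
F3 | step 7 | 3-methoxy-4-(triisopropylsilyloxy)benzyl ether of F2 at the ring C phenol | COc1cc(ccc1O)[C@H]1OC[C@H]2[C@@H]1CO[C@@H]2c1cc(OC)c(OCc2ccc(O[Si](C(C)C)(C(C)C)C(C)C)c(OC)c2)c(Br)c1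
F4 | step 13 | rac-1-[3-methoxy-4-(triisopropylsilyloxy)phenyl]prop-2-yn-1-yl methyl carbonate | COC(=O)OC(C#C)c1ccc(O[Si](C(C)C)(C(C)C)C(C)C)c(OC)c1
F5 | step 13 | (S)-1-[3-methoxy-4-(triisopropylsilyloxy)phenyl]prop-2-yn-1-yl ether of 13 | COCOc1ccc(cc1OC)[C@H]1OC[C@H]2[C@@H]1CO[C@@H]2c1cc(OC)c(O[C@@H](C#C)c2ccc(O[Si](C(C)C)(C(C)C)C(C)C)c(OC)c2)c(Br)c1
F6 | step 13 | (2R)-3-methylene-2-[3-methoxy-4-(triisopropylsilyloxy)phenyl]-2,3-dihydrobenzofuran on the furofuran of 13 | COCOc1ccc(cc1OC)[C@H]1OC[C@H]2[C@@H]1CO[C@@H]2c1cc(OC)c2c(c1)C(=C)[C@@H](c1ccc(O[Si](C(C)C)(C(C)C)C(C)C)c(OC)c1)O2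
F7 | step 15 | free ring B phenol of 20 (MOM removed) | Oc1ccc(cc1OC)[C@H]1OC[C@H]2[C@@H]1CO[C@@H]2c1cc(OC)c2c(c1)[C@@H](CO)[C@@H](c1ccc(O[Si](C(C)C)(C(C)C)C(C)C)c(OC)c1)O2
F8 | step 22 | 1-[4-(tert-butyldimethylsilyloxy)-3-methoxyphenyl]ethanone | CC(=O)c1ccc(O[Si](C)(C)C(C)(C)C)c(OC)c1
F9 | step 22 | deoxybenzoin: 34 lacking the CH2OTBS group at the α-carbon | COc1cc(C(=O)Cc2cc([C@H]3OC[C@H]4[C@@H]3CO[C@@H]4c3cc(OC)c4c(c3)[C@@H](CO[Si](C)(C)C(C)(C)C)[C@@H](c3ccc(O[Si](C(C)C)(C(C)C)C(C)C)c(OC)c3)O4)cc(OC)c2O[Si](C)(C)C(C)(C)C)ccc1O[Si](C)(C)C(C)(C)C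
F10 | step 22 | (Z)-trimethylsilyl enol ether of F9 | COc1cc(/C(O[Si](C)(C)C)=C/c2cc([C@H]3OC[C@H]4[C@@H]3CO[C@@H]4c3cc(OC)c4c(c3)[C@@H](CO[Si](C)(C)C(C)(C)C)[C@@H](c3ccc(O[Si](C(C)C)(C(C)C)C(C)C)c(OC)c3)O4)cc(OC)c2O[Si](C)(C)C(C)(C)C)ccc1O[Si](C)(C)C(C)(C)C
F11 | step 22 | (S)-β-hydroxy ketone: 34 with free CH2OH at the α-carbon | COc1cc(C(=O)[C@H](CO)c2cc([C@H]3OC[C@H]4[C@@H]3CO[C@@H]4c3cc(OC)c4c(c3)[C@@H](CO[Si](C)(C)C(C)(C)C)[C@@H](c3ccc(O[Si](C(C)C)(C(C)C)C(C)C)c(OC)c3)O4)cc(OC)c2O[Si](C)(C)C(C)(C)C)ccc1O[Si](C)(C)C(C)(C)C
F12 | step 23 | (R)-epi-35, the epimer of 35 at the ketone α-carbon | COc1cc(C(=O)[C@@H](CO)c2cc([C@H]3OC[C@H]4[C@@H]3CO[C@@H]4c3cc(OC)c4c(c3)[C@@H](CO)[C@@H](c3ccc(O)c(OC)c3)O4)cc(OC)c2O)ccc1O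
A1 | alternative 1 | cis-5-(dimethoxymethyl)-7-methoxy-2-[4-(tert-butyldimethylsilyloxy)-3-methoxyphenyl]-3-(tert-butyldimethylsilyloxymethyl)-2,3-dihydrobenzofuran | COC(OC)c1cc(OC)c2c(c1)[C@@H](CO[Si](C)(C)C(C)(C)C)[C@@H](c1ccc(O[Si](C)(C)C(C)(C)C)c(OC)c1)O2
A2 | alternative 1 | 6-(dimethoxymethyl)-4-methoxy-3-{[1-aryl-2-(silyloxymethyl)but-3-yn-1-yl]oxy}-2H-pyran-2-one, configured as in A1 | C#C[C@@H](CO[Si](C)(C)C(C)(C)C)[C@@H](c1ccc(O[Si](C)(C)C(C)(C)C)c(OC)c1)OC1=C(OC)C=C(C(OC)OC)OC1=O
A3 | alternative 2 | C2-symmetric protected bis-ketone | COc1cc(C(=O)[C@H](CO[Si](C)(C)C(C)(C)C)c2cc([C@H]3OC[C@H]4[C@@H]3CO[C@@H]4c3cc(OC)c(OCOC)c(c3)[C@@H](CO[Si](C)(C)C(C)(C)C)C(=O)c3ccc(O[Si](C)(C)C(C)(C)C)c(OC)c3)cc(OC)c2OCOC)ccc1O[Si](C)(C)C(C)(C)C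
A4 | alternative 2 | C2-symmetric bis(S-ethyl 2-aryl-3-silyloxypropanethioate) on the furofuran | CCSC(=O)[C@H](CO[Si](C)(C)C(C)(C)C)c1cc(cc(OC)c1OCOC)[C@H]1OC[C@H]2[C@@H]1CO[C@@H]2c1cc(OC)c(OCOC)c(c1)[C@@H](CO[Si](C)(C)C(C)(C)C)C(=O)SCC
A5 | alternative 2 | [4-(tert-butyldimethylsilyloxy)-3-methoxyphenyl]boronic acid | COc1cc(B(O)O)ccc1O[Si](C)(C)C(C)(C)C
A6 | alternative 3 | furofuranone carrying the bromo ring B and the cis-dihydrobenzofuran | Brc1cc(cc(OC)c1O[Si](C(C)C)(C(C)C)C(C)C)[C@H]3OC[C@H]4[C@@H]3C(=O)O[C@@H]4c3cc(OC)c4c(c3)[C@@H](CO[Si](C)(C)C(C)(C)C)[C@@H](c3ccc(O[Si](C)(C)C(C)(C)C)c(OC)c3)O4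
A7 | alternative 3 | tert-butyl 2-aryl-6-aryl-3-oxabicyclo[3.1.0]hexane-1-carboxylate, C7 and C8′ configured as in A6, cyclopropane aryl carbon unassigned | Brc1cc(cc(OC)c1O[Si](C(C)C)(C(C)C)C(C)C)[C@H]1OC[C@@H]2C(c3cc(OC)c4c(c3)[C@@H](CO[Si](C)(C)C(C)(C)C)[C@@H](c3ccc(O[Si](C)(C)C(C)(C)C)c(OC)c3)O4)[C@]12C(=O)OC(C)(C)C
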